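**Retrosynthetic overview**

1. Feature: both end rings are ring-opened limonenes. In carotenoid numbering C2 is limonene C4, C1 is the isopropenyl carbon, the side-chain methylene C1″ is limonene C3, and C3–C4–C5(CH3) is limonene C5–C6–C1(CH3). Ring A (2R) maps onto (R)-limonene and ring B (2′S), its mirror image, onto (S)-limonene.
2. Key disconnection, C1–C6 of each ring: H2SO4 cyclisation of a limonene-derived 2-substituted pseudoionone (isopropenyl → C1 cation → capture by the C5=C6 alkene). The side-chain carbonyl is carried as an N,N-dimethylamide, which is fully O-protonated in the acid: it cannot close a γ-lactone onto C1, as an acid or ester in this γ,δ-unsaturated position would, and its charge disfavours a cation at C2.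
3. After ring closure the amide is reduced to the aldehyde and olefinated: Wittig (prenyl, ring A); Knoevenagel then i-Bu2AlH (bis-hydroxymethyl alkene, ring B).
4. Polyene: C11=C12 and C11′=C12′ come from two Wittig reactions of the ring A and ring B phosphonium salts on 2,7-dimethylocta-2,4,6-trienedial, so the free diol of ring B never meets an oxidant and needs no protecting group.
5. Ring order: ring A (step 7), then ring B (step 19); the halves meet in steps 12 and 25.

Key step: step 7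

Remark: centres and double bonds that are erased later (epoxide carbons, propargylic and allylic carbinol carbons, the allene axis, the C5=C6 geometry of 14 and 37) should form as mixtures and are drawn without descriptor or as the major isomer. Steps 13–21 repeat steps 1–9 on (S)-limonene; step 19 is the key step for ring B.

**Route**

Step 1
Reactants: 1 (R)-(+)-limonene
Product: 2 (4R)-limonene 1,2-oxide (cis/trans mixture)
Conditions: mCPBA (1.0 equiv), CH2Cl2, 0 °C
Reagents that add atoms: mCPBA, OOC(=O)c1cccc(Cl)c1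
Why: Prilezhaev epoxidation; the trisubstituted ring alkene is more electron-rich than the 1,1-disubstituted isopropenyl group, so one equivalent of peracid should take the ring alkene only, and both epoxide diastereomers converge in step 2.

Step 2
Reactants: 2 (4R)-limonene 1,2-oxide
Product: 4 (3R)-6-oxo-3-(prop-1-en-2-yl)heptanal, via diol 3 (not isolated)
Conditions: H5IO6 (1.2 equiv), THF/H2O, 0 °C to rt
Reagents that add atoms: water, O
Why: Periodic acid hydrolyses the epoxide to the 1,2-diol and cleaves it in the same flask (Malaprade glycol cleavage), opening the ring between limonene C1 and C2; the stereocentre is β to the new aldehyde and cannot enolise.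

Step 3
Reactants: 4 (3R)-6-oxo-3-(prop-1-en-2-yl)heptanal
Product: 5 (3R)-6-oxo-3-(prop-1-en-2-yl)heptanoic acid
Conditions: NaClO2, NaH2PO4, 2-methylbut-2-ene, t-BuOH/H2O, 0 °C to rt
Reagents that add atoms: sodium chlorite, [Na+].[O-]Cl=O
Why: Pinnick oxidation touches only the aldehyde, and the alkene scavenger removes HOCl before it can add to the isopropenyl group.

Step 4
Reactants: 5 (3R)-6-oxo-3-(prop-1-en-2-yl)heptanoic acid
Product: 7 (3R)-N,N-dimethyl-6-oxo-3-(prop-1-en-2-yl)heptanamide, via acyl imidazole 6 (not isolated)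
Conditions: CDI, THF, rt; then Me2NH (2 M in THF), rt
Reagents that add atoms: dimethylamine, CNC
Why: Acyl imidazole formation and aminolysis is a standard amide synthesis, and the tertiary amide is the spectator group that step 7 needs.

Step 5
Reactants: 7 (3R)-N,N-dimethyl-6-oxo-3-(prop-1-en-2-yl)heptanamide; 8 ethynylmagnesium bromide
Product: 9 (3R)-6-hydroxy-N,N,6-trimethyl-3-(prop-1-en-2-yl)oct-7-ynamide (6RS)
Conditions: 8 (1.5 equiv), THF, −20 to 0 °C; then sat. NH4Cl
Reagents that add atoms: ethynylmagnesium bromide 8, C#C[Mg]Br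
Why: Grignard addition to the methyl ketone; a tertiary amide does not react with an alkynyl Grignard reagent at this temperature, and the new carbinol centre is erased in step 6.

Step 6
Reactants: 9 (3R)-6-hydroxy-N,N,6-trimethyl-3-(prop-1-en-2-yl)oct-7-ynamide; 10 2-methoxypropene
Product: 14 (3R,6E,8E)-N,N,6-trimethyl-10-oxo-3-(prop-1-en-2-yl)undeca-6,8-dienamide (6E/6Z mixture), via mixed ketal 11 (not isolated), via propargyl isopropenyl ether 12 (not isolated), via allenyl ketone 13 (not isolated)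
Conditions: 10 (4 equiv), TsOH·H2O (1 mol%), toluene, 95 °C, sealed vessel; then NaOMe (0.2 equiv), MeOH, 0 °C
Reagents that add atoms: 2-methoxypropene 10, COC(C)=C
Why: Saucy–Marbet reaction as in the dehydrolinalool-to-pseudoionone conversion: enol ether exchange, propargyl Claisen [3,3] rearrangement to the β-ketoallene and base-mediated shift of the allene into conjugation; the amide and the isopropenyl group are spectators.

Step 7
Reactants: 14 (3R,6E,8E)-N,N,6-trimethyl-10-oxo-3-(prop-1-en-2-yl)undeca-6,8-dienamide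
Product: 15 N,N-dimethyl-2-[(1R)-2,2,4-trimethyl-3-[(1E)-3-oxobut-1-en-1-yl]cyclohex-3-en-1-yl]acetamide
Conditions: 96% H2SO4 (excess), CH2Cl2, −20 to 0 °C, short contact time; then ice/NaHCO3
Reagents that add atoms: none
Why: Protonation of the isopropenyl group, the only basic C=C because the dienone and the amide are O-protonated in this medium, gives the tertiary C1 cation, which is captured by C6 of the C5=C6 alkene through a chair-like transition state to form the C1–C6 bond, and loss of H-6 from the resulting C5 cation gives the conjugated β-isomer. The closest known reaction is the H2SO4 cyclisation of pseudoionone to β-ionone (cation–olefin cyclisation). The six-membered ring A closes in the 6-endo-trig mode with respect to the C5=C6 alkene, and both C5=C6 isomers of 14 converge because that alkene is consumed and re-formed inside the ring. No stereocentre is created; C2 is the limonene C4 centre and only has to survive. The selectivity needed is ring closure ahead of a 1,2-hydride shift from C2 or proton loss from C2, and the amidium group two atoms from C2 is expected to secure it by making a C2 cation much less stable than the C1 cation, while its full protonation rules out the neighbouring-group lactonisation that an acid or ester at this position would undergo. Low temperature and short contact time limit whatever reversible proton loss at C2 remains.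

Step 8
Reactants: 15 N,N-dimethyl-2-[(1R)-2,2,4-trimethyl-3-[(1E)-3-oxobut-1-en-1-yl]cyclohex-3-en-1-yl]acetamide; 16 vinylmagnesium bromide
Product: 17 2-[(1R)-3-[(1E)-3-hydroxy-3-methylpenta-1,4-dien-1-yl]-2,2,4-trimethylcyclohex-3-en-1-yl]-N,N-dimethylacetamide (carbinol RS)
Conditions: 16 (1.5 equiv), THF, −78 to −30 °C; then sat. NH4Cl
Reagents that add atoms: vinylmagnesium bromide 16, C=C[Mg]Br
Why: Grignard 1,2-addition to the conjugated methyl ketone as in the vinyl-β-ionol synthesis; the N,N-dialkylamide is far less electrophilic and should stay, and the carbinol centre is destroyed in step 11.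

Step 9
Reactants: 17 2-[(1R)-3-[(1E)-3-hydroxy-3-methylpenta-1,4-dien-1-yl]-2,2,4-trimethylcyclohex-3-en-1-yl]-N,N-dimethylacetamide
Product: 18 2-[(1R)-3-[(1E)-3-hydroxy-3-methylpenta-1,4-dien-1-yl]-2,2,4-trimethylcyclohex-3-en-1-yl]acetaldehyde
Conditions: LiAlH(OEt)3 (2.5 equiv, from LiAlH4 and EtOAc), Et2O/THF, 0 °C; then aq. KNaC4H4O6 (potassium sodium tartrate)
Reagents that add atoms: none
Why: Partial reduction of a tertiary amide with an alkoxyaluminium hydride stops at the aluminium hemiaminal, which gives the aldehyde on hydrolysis; the alkenes are inert and the tertiary alkoxide only consumes one hydride.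

Step 10
Reactants: 18 2-[(1R)-3-[(1E)-3-hydroxy-3-methylpenta-1,4-dien-1-yl]-2,2,4-trimethylcyclohex-3-en-1-yl]acetaldehyde; 19 isopropyltriphenylphosphonium iodide
Product: 20 (1E)-3-methyl-1-[(5R)-2,6,6-trimethyl-5-(3-methylbut-2-en-1-yl)cyclohex-1-en-1-yl]penta-1,4-dien-3-ol
Conditions: 19 (2.3 equiv), n-BuLi, THF, 0 °C; then 18, −78 °C to rt
Reagents that add atoms: isopropyltriphenylphosphonium iodide 19, CC(C)[P+](c1ccccc1)(c1ccccc1)c1ccccc1.[I-]
Why: Wittig olefination with the non-stabilised isopropylidene ylide gives the prenyl alkene with no E/Z question; the excess ylide covers the free hydroxyl.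

Step 11
Reactants: 20 (1E)-3-methyl-1-[(5R)-2,6,6-trimethyl-5-(3-methylbut-2-en-1-yl)cyclohex-1-en-1-yl]penta-1,4-dien-3-ol; 21 triphenylphosphine hydrobromide
Product: 22 [(2E,4E)-3-methyl-5-[(5R)-2,6,6-trimethyl-5-(3-methylbut-2-en-1-yl)cyclohex-1-en-1-yl]penta-2,4-dien-1-yl]triphenylphosphonium bromide
Conditions: 21 (1.05 equiv), MeOH, 0 °C to rt; crystallisation
Reagents that add atoms: triphenylphosphine hydrobromide 21, [Br-].[PH+](c1ccccc1)(c1ccccc1)c1ccccc1
Why: Acid ionises the tertiary bis-allylic alcohol and triphenylphosphine captures the delocalised cation at its primary terminus (allylic transposition, the standard route from vinyl-β-ionol to the C15 Wittig salt); the isolated prenyl alkene should survive as the isopropylidene group does in the corresponding lycopene salt.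

Step 12
Reactants: 22 ring A phosphonium bromide; 23 (2E,4E,6E)-2,7-dimethylocta-2,4,6-trienedial
Product: 25 (2E,4E,6E,8E,10E,12E)-2,7,11-trimethyl-13-[(5R)-2,6,6-trimethyl-5-(3-methylbut-2-en-1-yl)cyclohex-1-en-1-yl]trideca-2,4,6,8,10,12-hexaenal, via phosphorane 24 (not isolated)
Conditions: 23 (3 equiv), NaOMe (1.1 equiv), CH2Cl2/MeOH, 0 °C to rt, salt and base added slowly to the dialdehyde; then heptane, 90 °C
Reagents that add atoms: 2,7-dimethylocta-2,4,6-trienedial 23, O=C/C(C)=C/C=C/C=C(C)/C=O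
Why: Wittig reaction of the allylic ylide with one aldehyde group of the dialdehyde, kept in excess to suppress double condensation; the new C11=C12 bond should form as an E/Z mixture that heating equilibrates to the all-E isomer.

Step 13
Reactants: 26 (S)-(−)-limonene
Product: 27 (4S)-limonene 1,2-oxide (cis/trans mixture)
Conditions: mCPBA (1.0 equiv), CH2Cl2, 0 °C
Reagents that add atoms: mCPBA, OOC(=O)c1cccc(Cl)c1
Why: Prilezhaev epoxidation of the more electron-rich ring alkene, as in step 1.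

Step 14
Reactants: 27 (4S)-limonene 1,2-oxide
Product: 29 (3S)-6-oxo-3-(prop-1-en-2-yl)heptanal, via diol 28 (not isolated)
Conditions: H5IO6 (1.2 equiv), THF/H2O, 0 °C to rt
Reagents that add atoms: water, O
Why: Epoxide hydrolysis and Malaprade cleavage in one flask, as in step 2.

Step 15
Reactants: 29 (3S)-6-oxo-3-(prop-1-en-2-yl)heptanal
Product: 30 (3S)-6-oxo-3-(prop-1-en-2-yl)heptanoic acid
Conditions: NaClO2, NaH2PO4, 2-methylbut-2-ene, t-BuOH/H2O, 0 °C to rt
Reagents that add atoms: sodium chlorite, [Na+].[O-]Cl=O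
Why: Pinnick oxidation, as in step 3.

Step 16
Reactants: 30 (3S)-6-oxo-3-(prop-1-en-2-yl)heptanoic acid
Product: 32 (3S)-N,N-dimethyl-6-oxo-3-(prop-1-en-2-yl)heptanamide, via acyl imidazole 31 (not isolated)
Conditions: CDI, THF, rt; then Me2NH (2 M in THF), rt
Reagents that add atoms: dimethylamine, CNC
Why: Amide formation through the acyl imidazole, as in step 4.

Step 17
Reactants: 32 (3S)-N,N-dimethyl-6-oxo-3-(prop-1-en-2-yl)heptanamide; 8 ethynylmagnesium bromide
Product: 33 (3S)-6-hydroxy-N,N,6-trimethyl-3-(prop-1-en-2-yl)oct-7-ynamide (6RS)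
Conditions: 8 (1.5 equiv), THF, −20 to 0 °C; then sat. NH4Cl
Reagents that add atoms: ethynylmagnesium bromide 8, C#C[Mg]Br
Why: Chemoselective Grignard addition to the methyl ketone, as in step 5.

Step 18
Reactants: 33 (3S)-6-hydroxy-N,N,6-trimethyl-3-(prop-1-en-2-yl)oct-7-ynamide; 10 2-methoxypropene
Product: 37 (3S,6E,8E)-N,N,6-trimethyl-10-oxo-3-(prop-1-en-2-yl)undeca-6,8-dienamide (6E/6Z mixture), via mixed ketal 34 (not isolated), via propargyl isopropenyl ether 35 (not isolated), via allenyl ketone 36 (not isolated)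
Conditions: 10 (4 equiv), TsOH·H2O (1 mol%), toluene, 95 °C, sealed vessel; then NaOMe (0.2 equiv), MeOH, 0 °C
Reagents that add atoms: 2-methoxypropene 10, COC(C)=C
Why: Saucy–Marbet reaction and allene-to-dienone isomerisation, as in step 6.

Step 19
Reactants: 37 (3S,6E,8E)-N,N,6-trimethyl-10-oxo-3-(prop-1-en-2-yl)undeca-6,8-dienamide
Product: 38 N,N-dimethyl-2-[(1S)-2,2,4-trimethyl-3-[(1E)-3-oxobut-1-en-1-yl]cyclohex-3-en-1-yl]acetamide
Conditions: 96% H2SO4 (excess), CH2Cl2, −20 to 0 °C, short contact time; then ice/NaHCO3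
Reagents that add atoms: none
Why: The cation–olefin cyclisation of step 7 in the enantiomeric series closes ring B through the C1′–C6′ bond (6-endo-trig), with C2′ carried from (S)-limonene and protected by the same amidium effect.

Step 20
Reactants: 38 N,N-dimethyl-2-[(1S)-2,2,4-trimethyl-3-[(1E)-3-oxobut-1-en-1-yl]cyclohex-3-en-1-yl]acetamide; 16 vinylmagnesium bromide
Product: 39 2-[(1S)-3-[(1E)-3-hydroxy-3-methylpenta-1,4-dien-1-yl]-2,2,4-trimethylcyclohex-3-en-1-yl]-N,N-dimethylacetamide (carbinol RS)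
Conditions: 16 (1.5 equiv), THF, −78 to −30 °C; then sat. NH4Cl
Reagents that add atoms: vinylmagnesium bromide 16, C=C[Mg]Br
Why: Ketone-selective Grignard 1,2-addition, as in step 8.

Step 21
Reactants: 39 2-[(1S)-3-[(1E)-3-hydroxy-3-methylpenta-1,4-dien-1-yl]-2,2,4-trimethylcyclohex-3-en-1-yl]-N,N-dimethylacetamide
Product: 40 2-[(1S)-3-[(1E)-3-hydroxy-3-methylpenta-1,4-dien-1-yl]-2,2,4-trimethylcyclohex-3-en-1-yl]acetaldehyde
Conditions: LiAlH(OEt)3 (2.5 equiv), Et2O/THF, 0 °C; then aq. KNaC4H4O6 (potassium sodium tartrate)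
Reagents that add atoms: none
Why: Partial hydride reduction of the tertiary amide to the aldehyde, as in step 9.

Step 22
Reactants: 40 2-[(1S)-3-[(1E)-3-hydroxy-3-methylpenta-1,4-dien-1-yl]-2,2,4-trimethylcyclohex-3-en-1-yl]acetaldehyde; 41 dimethyl malonate
Product: 42 dimethyl 2-[2-[(1S)-3-[(1E)-3-hydroxy-3-methylpenta-1,4-dien-1-yl]-2,2,4-trimethylcyclohex-3-en-1-yl]ethylidene]propanedioate
Conditions: 41 (1.2 equiv), piperidine (cat.), AcOH (cat.), MgSO4, CH2Cl2, rt
Reagents that add atoms: dimethyl malonate 41, COC(=O)CC(=O)OC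
Why: Knoevenagel condensation at the only aldehyde; the two ester groups are identical, so the new alkene has no geometric isomers, and the mild amine/acid pair should leave the tertiary bis-allylic alcohol alone.

Step 23
Reactants: 42 dimethyl 2-[2-[(1S)-3-[(1E)-3-hydroxy-3-methylpenta-1,4-dien-1-yl]-2,2,4-trimethylcyclohex-3-en-1-yl]ethylidene]propanedioate
Product: 43 2-[2-[(1S)-3-[(1E)-3-hydroxy-3-methylpenta-1,4-dien-1-yl]-2,2,4-trimethylcyclohex-3-en-1-yl]ethylidene]propane-1,3-diol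
Conditions: i-Bu2AlH (6 equiv), CH2Cl2, −78 to −20 °C; then aq. KNaC4H4O6 (potassium sodium tartrate)
Reagents that add atoms: none
Why: The Lewis-acidic aluminium hydride reduces both conjugated esters by 1,2-delivery to the allylic alcohols (enoate-to-allylic-alcohol reduction) and leaves the C=C in place.

Step 24
Reactants: 43 triol; 21 triphenylphosphine hydrobromide
Product: 44 [(2E,4E)-5-[(5S)-5-[4-hydroxy-3-(hydroxymethyl)but-2-en-1-yl]-2,6,6-trimethylcyclohex-1-en-1-yl]-3-methylpenta-2,4-dien-1-yl]triphenylphosphonium bromide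
Conditions: 21 (1.05 equiv), MeOH, 0 °C to rt
Reagents that add atoms: triphenylphosphine hydrobromide 21, [Br-].[PH+](c1ccccc1)(c1ccccc1)c1ccccc1
Why: Wittig salt formation with allylic transposition as in step 11; the tertiary bis-allylic alcohol ionises far more readily than the two primary allylic hydroxyls, which should therefore stay free.

Step 25
Reactants: 44 ring B phosphonium bromide; 25 ring A aldehyde
Product: 46 (2R,2′S)-2-(3-methylbut-2-en-1-yl)-2′-[4-hydroxy-3-(hydroxymethyl)but-2-en-1-yl]-β,β-carotene (target), via phosphorane 45 (not isolated)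
Conditions: NaOMe (3.5 equiv), CH2Cl2/MeOH, 0 °C to rt, Ar, dark; then EtOH, reflux; crystallisation
Reagents that add atoms: none
Why: Wittig reaction forming C11′=C12′, of the kind used with hydroxylated C15 salts in xanthophyll synthesis, where alkoxide formation at free hydroxyls does no harm; heating should equilibrate the new double bond to the all-E polyene.

**Compound list**

1 | (R)-(+)-limonene | CC1=CC[C@@H](CC1)C(C)=C | starting material
2 | (4R)-1-methyl-4-(prop-1-en-2-yl)-7-oxabicyclo[4.1.0]heptane (limonene 1,2-oxide, cis/trans) | CC1(O2)C2C[C@@H](CC1)C(C)=C | intermediate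
3 | (4R)-1-methyl-4-(prop-1-en-2-yl)cyclohexane-1,2-diol (not isolated) | CC1(O)C(O)C[C@@H](CC1)C(C)=C | intermediate
4 | (3R)-6-oxo-3-(prop-1-en-2-yl)heptanal | O=CC[C@@H](CCC(C)=O)C(C)=C | intermediate
5 | (3R)-6-oxo-3-(prop-1-en-2-yl)heptanoic acid | OC(=O)C[C@@H](CCC(C)=O)C(C)=C | intermediate
6 | 1-[(3R)-6-oxo-3-(prop-1-en-2-yl)heptanoyl]-1H-imidazole (not isolated) | O=C(C[C@@H](CCC(C)=O)C(C)=C)n1ccnc1 | intermediate
7 | (3R)-N,N-dimethyl-6-oxo-3-(prop-1-en-2-yl)heptanamide | CN(C)C(=O)C[C@@H](CCC(C)=O)C(C)=C | intermediate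
8 | ethynylmagnesium bromide | C#C[Mg]Br | starting material
9 | (3R)-6-hydroxy-N,N,6-trimethyl-3-(prop-1-en-2-yl)oct-7-ynamide (6RS) | CN(C)C(=O)C[C@@H](CCC(C)(O)C#C)C(C)=C | intermediate
10 | 2-methoxypropene | COC(C)=C | starting material
11 | (3R)-6-[(2-methoxypropan-2-yl)oxy]-N,N,6-trimethyl-3-(prop-1-en-2-yl)oct-7-ynamide (mixed ketal, not isolated) | CN(C)C(=O)C[C@@H](CCC(C)(OC(C)(C)OC)C#C)C(C)=C | intermediate
12 | (3R)-N,N,6-trimethyl-3-(prop-1-en-2-yl)-6-(prop-1-en-2-yloxy)oct-7-ynamide (not isolated) | CN(C)C(=O)C[C@@H](CCC(C)(OC(C)=C)C#C)C(C)=C | intermediate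
13 | (3R)-N,N,6-trimethyl-10-oxo-3-(prop-1-en-2-yl)undeca-6,7-dienamide (not isolated) | CN(C)C(=O)C[C@@H](CCC(C)=C=CCC(C)=O)C(C)=C | intermediate
14 | (3R,6E,8E)-N,N,6-trimethyl-10-oxo-3-(prop-1-en-2-yl)undeca-6,8-dienamide (with 6Z isomer) | CN(C)C(=O)C[C@@H](CC/C(C)=C/C=C/C(C)=O)C(C)=C | intermediate
15 | N,N-dimethyl-2-[(1R)-2,2,4-trimethyl-3-[(1E)-3-oxobut-1-en-1-yl]cyclohex-3-en-1-yl]acetamide | CN(C)C(=O)C[C@H]1CCC(C)=C(/C=C/C(C)=O)C1(C)C | intermediate
16 | vinylmagnesium bromide | C=C[Mg]Br | starting material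
17 | 2-[(1R)-3-[(1E)-3-hydroxy-3-methylpenta-1,4-dien-1-yl]-2,2,4-trimethylcyclohex-3-en-1-yl]-N,N-dimethylacetamide | CN(C)C(=O)C[C@H]1CCC(C)=C(/C=C/C(C)(O)C=C)C1(C)C | intermediate
18 | 2-[(1R)-3-[(1E)-3-hydroxy-3-methylpenta-1,4-dien-1-yl]-2,2,4-trimethylcyclohex-3-en-1-yl]acetaldehyde | O=CC[C@H]1CCC(C)=C(/C=C/C(C)(O)C=C)C1(C)C | intermediate
19 | isopropyltriphenylphosphonium iodide | CC(C)[P+](c1ccccc1)(c1ccccc1)c1ccccc1.[I-] | starting material
20 | (1E)-3-methyl-1-[(5R)-2,6,6-trimethyl-5-(3-methylbut-2-en-1-yl)cyclohex-1-en-1-yl]penta-1,4-dien-3-ol | CC(C)=CC[C@H]1CCC(C)=C(/C=C/C(C)(O)C=C)C1(C)C | intermediate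
21 | triphenylphosphine hydrobromide | [Br-].[PH+](c1ccccc1)(c1ccccc1)c1ccccc1 | starting material
22 | [(2E,4E)-3-methyl-5-[(5R)-2,6,6-trimethyl-5-(3-methylbut-2-en-1-yl)cyclohex-1-en-1-yl]penta-2,4-dien-1-yl]triphenylphosphonium bromide | CC(C)=CC[C@H]1CCC(C)=C(/C=C/C(C)=C/C[P+](c2ccccc2)(c2ccccc2)c2ccccc2)C1(C)C.[Br-] | intermediate
23 | (2E,4E,6E)-2,7-dimethylocta-2,4,6-trienedial | O=C/C(C)=C/C=C/C=C(C)/C=O | starting material
24 | ring A phosphorane from 22 (not isolated) | CC(C)=CC[C@H]1CCC(C)=C(/C=C/C(C)=C/C=P(c2ccccc2)(c2ccccc2)c2ccccc2)C1(C)C | intermediate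
25 | (2E,4E,6E,8E,10E,12E)-2,7,11-trimethyl-13-[(5R)-2,6,6-trimethyl-5-(3-methylbut-2-en-1-yl)cyclohex-1-en-1-yl]trideca-2,4,6,8,10,12-hexaenal | CC(C)=CC[C@H]1CCC(C)=C(/C=C/C(C)=C/C=C/C(C)=C/C=C/C=C(C)/C=O)C1(C)C | intermediate
26 | (S)-(−)-limonene | CC1=CC[C@H](CC1)C(C)=C | starting material
27 | (4S)-1-methyl-4-(prop-1-en-2-yl)-7-oxabicyclo[4.1.0]heptane (cis/trans) | CC1(O2)C2C[C@H](CC1)C(C)=C | intermediate
28 | (4S)-1-methyl-4-(prop-1-en-2-yl)cyclohexane-1,2-diol (not isolated) | CC1(O)C(O)C[C@H](CC1)C(C)=C | intermediate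
29 | (3S)-6-oxo-3-(prop-1-en-2-yl)heptanal | O=CC[C@H](CCC(C)=O)C(C)=C | intermediate
30 | (3S)-6-oxo-3-(prop-1-en-2-yl)heptanoic acid | OC(=O)C[C@H](CCC(C)=O)C(C)=C | intermediate
31 | 1-[(3S)-6-oxo-3-(prop-1-en-2-yl)heptanoyl]-1H-imidazole (not isolated) | O=C(C[C@H](CCC(C)=O)C(C)=C)n1ccnc1 | intermediate
32 | (3S)-N,N-dimethyl-6-oxo-3-(prop-1-en-2-yl)heptanamide | CN(C)C(=O)C[C@H](CCC(C)=O)C(C)=C | intermediate
33 | (3S)-6-hydroxy-N,N,6-trimethyl-3-(prop-1-en-2-yl)oct-7-ynamide (6RS) | CN(C)C(=O)C[C@H](CCC(C)(O)C#C)C(C)=C | intermediate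
34 | (3S)-6-[(2-methoxypropan-2-yl)oxy]-N,N,6-trimethyl-3-(prop-1-en-2-yl)oct-7-ynamide (not isolated) | CN(C)C(=O)C[C@H](CCC(C)(OC(C)(C)OC)C#C)C(C)=C | intermediate
35 | (3S)-N,N,6-trimethyl-3-(prop-1-en-2-yl)-6-(prop-1-en-2-yloxy)oct-7-ynamide (not isolated) | CN(C)C(=O)C[C@H](CCC(C)(OC(C)=C)C#C)C(C)=C | intermediate
36 | (3S)-N,N,6-trimethyl-10-oxo-3-(prop-1-en-2-yl)undeca-6,7-dienamide (not isolated) | CN(C)C(=O)C[C@H](CCC(C)=C=CCC(C)=O)C(C)=C | intermediate
37 | (3S,6E,8E)-N,N,6-trimethyl-10-oxo-3-(prop-1-en-2-yl)undeca-6,8-dienamide (with 6Z isomer) | CN(C)C(=O)C[C@H](CC/C(C)=C/C=C/C(C)=O)C(C)=C | intermediate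
38 | N,N-dimethyl-2-[(1S)-2,2,4-trimethyl-3-[(1E)-3-oxobut-1-en-1-yl]cyclohex-3-en-1-yl]acetamide | CN(C)C(=O)C[C@@H]1CCC(C)=C(/C=C/C(C)=O)C1(C)C | intermediate
39 | 2-[(1S)-3-[(1E)-3-hydroxy-3-methylpenta-1,4-dien-1-yl]-2,2,4-trimethylcyclohex-3-en-1-yl]-N,N-dimethylacetamide | CN(C)C(=O)C[C@@H]1CCC(C)=C(/C=C/C(C)(O)C=C)C1(C)C | intermediate
40 | 2-[(1S)-3-[(1E)-3-hydroxy-3-methylpenta-1,4-dien-1-yl]-2,2,4-trimethylcyclohex-3-en-1-yl]acetaldehyde | O=CC[C@@H]1CCC(C)=C(/C=C/C(C)(O)C=C)C1(C)C | intermediate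
41 | dimethyl malonate | COC(=O)CC(=O)OC | starting material
42 | dimethyl 2-[2-[(1S)-3-[(1E)-3-hydroxy-3-methylpenta-1,4-dien-1-yl]-2,2,4-trimethylcyclohex-3-en-1-yl]ethylidene]propanedioate | COC(=O)C(=CC[C@@H]1CCC(C)=C(/C=C/C(C)(O)C=C)C1(C)C)C(=O)OC | intermediate
43 | 2-[2-[(1S)-3-[(1E)-3-hydroxy-3-methylpenta-1,4-dien-1-yl]-2,2,4-trimethylcyclohex-3-en-1-yl]ethylidene]propane-1,3-diol | OCC(CO)=CC[C@@H]1CCC(C)=C(/C=C/C(C)(O)C=C)C1(C)C | intermediate
44 | [(2E,4E)-5-[(5S)-5-[4-hydroxy-3-(hydroxymethyl)but-2-en-1-yl]-2,6,6-trimethylcyclohex-1-en-1-yl]-3-methylpenta-2,4-dien-1-yl]triphenylphosphonium bromide | OCC(CO)=CC[C@@H]1CCC(C)=C(/C=C/C(C)=C/C[P+](c2ccccc2)(c2ccccc2)c2ccccc2)C1(C)C.[Br-] | intermediate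
45 | ring B phosphorane from 44 (not isolated) | OCC(CO)=CC[C@@H]1CCC(C)=C(/C=C/C(C)=C/C=P(c2ccccc2)(c2ccccc2)c2ccccc2)C1(C)C | intermediate
46 | (2R,2′S)-2-(3-methylbut-2-en-1-yl)-2′-[4-hydroxy-3-(hydroxymethyl)but-2-en-1-yl]-β,β-carotene | CC(C)=CC[C@H]1CCC(C)=C(/C=C/C(C)=C/C=C/C(C)=C/C=C/C=C(C)/C=C/C=C(C)/C=C/C2=C(C)CC[C@@H](CC=C(CO)CO)C2(C)C)C1(C)C | target

**Summary**

Total step count: 25.
Longest linear sequence: 13 steps (steps 1–12 and 25; the ring B branch, steps 13–25, is equally long).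

Steps most likely to fail:

1. Step 7 (and its mirror image, step 19). The C1 cation may lose the C2 proton or take a 1,2-hydride shift from C2 before it cyclises. Return of the hydrogen to either face would erode the C2 configuration, and the wrong enantiomer would end up as an inseparable diastereomer of the carotenoid. Fallback: the amide nitrogen is made stereogenic, so that a C2 epimer becomes a separable diastereomer. Acid 5 is coupled (CDI) with (S)-2-(methoxymethyl)pyrrolidine to the keto amide F1. The operations of steps 5, 6 and 7 then give the ethynyl carbinol F2, the dienone amide F3 and the cyclised amide F4, from which the C2 epimer is removed by chromatography or crystallisation. Vinylmagnesium bromide as in step 8 gives the vinyl carbinol F5, and LiAlH(OEt)3 reduction returns to aldehyde 18. For ring B the same sequence sets out from acid 30, runs through the keto amide F6, the ethynyl carbinol F7, the dienone amide F8, the cyclised amide F9 and the vinyl carbinol F10, and returns to aldehyde 40.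

2. Step 22. Under amine catalysis the α-unbranched aldehyde 40 may self-condense, and the alkylidene malonate may take up a second malonate or lose conjugation by double-bond migration. Fallback (it also bypasses step 23): a Morita–Baylis–Hillman reaction of 40 with methyl acrylate and DABCO gives the hydroxy acrylate F11. Ac2O/pyridine gives the secondary allylic acetate F12. DABCO-catalysed allylic transposition moves the acetate to the primary carbon and gives the trisubstituted enoate F13; either alkene geometry serves, because the two oxygenated carbons become identical. i-Bu2AlH then reduces the ester and removes the acetate, returning to triol 43.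

3. Step 24. HBr may also ionise or substitute the two primary allylic hydroxyls of the side chain, leading to bromides or a bis-phosphonium salt. Fallback: triol 43 is acetylated at the two primary hydroxyls (Ac2O, pyridine, 0 °C) to the diacetate F14, PPh3·HBr gives the phosphonium diacetate F15, and the Wittig reaction with 25 under the conditions of step 25, where methoxide also removes the acetates, returns to target 46.

**Further compounds**

F1 | step 7 | (5R)-7-[(2S)-2-(methoxymethyl)pyrrolidin-1-yl]-5-(prop-1-en-2-yl)heptane-2,7-dione | COC[C@@H]1CCCN1C(=O)C[C@@H](CCC(C)=O)C(C)=C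
F2 | step 7 | (3R)-6-hydroxy-1-[(2S)-2-(methoxymethyl)pyrrolidin-1-yl]-6-methyl-3-(prop-1-en-2-yl)oct-7-yn-1-one | COC[C@@H]1CCCN1C(=O)C[C@@H](CCC(C)(O)C#C)C(C)=C
F3 | step 7 | (3E,5E,9R)-11-[(2S)-2-(methoxymethyl)pyrrolidin-1-yl]-6-methyl-9-(prop-1-en-2-yl)undeca-3,5-diene-2,11-dione | COC[C@@H]1CCCN1C(=O)C[C@@H](CC/C(C)=C/C=C/C(C)=O)C(C)=C
F4 | step 7 | 1-[(2S)-2-(methoxymethyl)pyrrolidin-1-yl]-2-[(1R)-2,2,4-trimethyl-3-[(1E)-3-oxobut-1-en-1-yl]cyclohex-3-en-1-yl]ethan-1-one | COC[C@@H]1CCCN1C(=O)C[C@H]2CCC(C)=C(/C=C/C(C)=O)C2(C)C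
F5 | step 7 | 2-[(1R)-3-[(1E)-3-hydroxy-3-methylpenta-1,4-dien-1-yl]-2,2,4-trimethylcyclohex-3-en-1-yl]-1-[(2S)-2-(methoxymethyl)pyrrolidin-1-yl]ethan-1-one | COC[C@@H]1CCCN1C(=O)C[C@H]2CCC(C)=C(/C=C/C(C)(O)C=C)C2(C)C
F6 | step 19 | (5S)-7-[(2S)-2-(methoxymethyl)pyrrolidin-1-yl]-5-(prop-1-en-2-yl)heptane-2,7-dione | COC[C@@H]1CCCN1C(=O)C[C@H](CCC(C)=O)C(C)=C
F7 | step 19 | (3S)-6-hydroxy-1-[(2S)-2-(methoxymethyl)pyrrolidin-1-yl]-6-methyl-3-(prop-1-en-2-yl)oct-7-yn-1-one | COC[C@@H]1CCCN1C(=O)C[C@H](CCC(C)(O)C#C)C(C)=C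
F8 | step 19 | (3E,5E,9S)-11-[(2S)-2-(methoxymethyl)pyrrolidin-1-yl]-6-methyl-9-(prop-1-en-2-yl)undeca-3,5-diene-2,11-dione | COC[C@@H]1CCCN1C(=O)C[C@H](CC/C(C)=C/C=C/C(C)=O)C(C)=C
F9 | step 19 | 1-[(2S)-2-(methoxymethyl)pyrrolidin-1-yl]-2-[(1S)-2,2,4-trimethyl-3-[(1E)-3-oxobut-1-en-1-yl]cyclohex-3-en-1-yl]ethan-1-one | COC[C@@H]1CCCN1C(=O)C[C@@H]2CCC(C)=C(/C=C/C(C)=O)C2(C)C
F10 | step 19 | 2-[(1S)-3-[(1E)-3-hydroxy-3-methylpenta-1,4-dien-1-yl]-2,2,4-trimethylcyclohex-3-en-1-yl]-1-[(2S)-2-(methoxymethyl)pyrrolidin-1-yl]ethan-1-one | COC[C@@H]1CCCN1C(=O)C[C@@H]2CCC(C)=C(/C=C/C(C)(O)C=C)C2(C)C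
F11 | step 22 | methyl 3-hydroxy-4-[(1S)-3-[(1E)-3-hydroxy-3-methylpenta-1,4-dien-1-yl]-2,2,4-trimethylcyclohex-3-en-1-yl]-2-methylidenebutanoate | COC(=O)C(=C)C(O)C[C@@H]1CCC(C)=C(/C=C/C(C)(O)C=C)C1(C)C
F12 | step 22 | methyl 3-acetoxy-4-[(1S)-3-[(1E)-3-hydroxy-3-methylpenta-1,4-dien-1-yl]-2,2,4-trimethylcyclohex-3-en-1-yl]-2-methylidenebutanoate | COC(=O)C(=C)C(OC(C)=O)C[C@@H]1CCC(C)=C(/C=C/C(C)(O)C=C)C1(C)C
F13 | step 22 | methyl 2-(acetoxymethyl)-4-[(1S)-3-[(1E)-3-hydroxy-3-methylpenta-1,4-dien-1-yl]-2,2,4-trimethylcyclohex-3-en-1-yl]but-2-enoate | COC(=O)C(COC(C)=O)=CC[C@@H]1CCC(C)=C(/C=C/C(C)(O)C=C)C1(C)C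
F14 | step 24 | 2-[2-[(1S)-3-[(1E)-3-hydroxy-3-methylpenta-1,4-dien-1-yl]-2,2,4-trimethylcyclohex-3-en-1-yl]ethylidene]propane-1,3-diyl diacetate | CC(=O)OCC(COC(C)=O)=CC[C@@H]1CCC(C)=C(/C=C/C(C)(O)C=C)C1(C)C
F15 | step 24 | [(2E,4E)-5-[(5S)-5-[4-acetoxy-3-(acetoxymethyl)but-2-en-1-yl]-2,6,6-trimethylcyclohex-1-en-1-yl]-3-methylpenta-2,4-dien-1-yl]triphenylphosphonium bromide | CC(=O)OCC(COC(C)=O)=CC[C@@H]1CCC(C)=C(/C=C/C(C)=C/C[P+](c2ccccc2)(c2ccccc2)c2ccccc2)C1(C)C.[Br-]
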